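## Retrosynthetic overview

- Numbering: C1 = CH3, C2 = CH(O-palmitoyl), C3 and C4 = CHOH, C5 = CH2, C6 = CHOH on C4 of oxazole ring A (2,4-disubstituted). Ring B is the 5-substituted oxazole.
- Enabling feature: O2-acyl on C2 and O4-H on C4 form a 1,3-anti diol monoester around the oxygenated C3. C4 can therefore be carried as a ketone. O3 then makes C3 the acidic, Z-enolisable alpha-carbon of that ketone, and C2 becomes the carbonyl carbon of acetaldehyde.
- Disconnections, part 1: the two O–Si bonds go last. Before that, the O2–acyl and C4–H bonds are cut together (Evans–Tishchenko reduction with hexadecanal). Before that, C2–C3 is cut (Z-boron syn-aldol, sets C2 and C3).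
- Disconnections, part 2: C5–C6 (enamine aldol of hydroxyacetone on its methyl side, sets C6 by catalysis), then the ring A C2–CH2 bond (Negishi coupling).
- No ring is formed. Rings A and B are both bought and only joined through the CH2 link.

Key step: step 5

Assumption: the Z-enol borinate with isopinocampheyl ligands from (−)-α-pinene is taken to attack the Re face of acetaldehyde, by analogy with the corresponding (Z)-crotylborane. If the sense is the opposite, (−)-Ipc2BCl is used and nothing else changes.

## Route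

Step 1
Reactants: 1 5-(chloromethyl)-1,3-oxazole; 2 ethyl 2-chloro-1,3-oxazole-4-carboxylate
Product: 4 ethyl 2-(1,3-oxazol-5-ylmethyl)-1,3-oxazole-4-carboxylate, via oxazol-5-ylmethylzinc chloride 3 (not isolated)
Conditions: 1, Zn dust, LiCl, THF, 25 °C; then 2, Pd(PPh3)4 (5 mol%), THF, 50 °C
Reagents that add atoms: none
Why: LiCl-assisted zinc insertion into the heterobenzylic C–Cl bond gives a non-basic zinc reagent that tolerates the ester and the acidic oxazole C–H bonds, and Negishi cross-coupling at the activated C2–Cl bond of ring A should join the two bought rings through the CH2 link.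

Step 2
Reactants: 4 ethyl 2-(1,3-oxazol-5-ylmethyl)-1,3-oxazole-4-carboxylate
Product: 5 2-(1,3-oxazol-5-ylmethyl)-1,3-oxazole-4-carbaldehyde
Conditions: i-Bu2AlH (1.2 equiv), CH2Cl2, −78 °C; then aq. potassium sodium tartrate
Reagents that add atoms: none
Why: Partial ester reduction with i-Bu2AlH should stop at the aluminium hemiacetal at −78 °C, which collapses to the aldehyde only on work-up, as is usual for oxazole-4-carboxylates.

Step 3
Reactants: 5 2-(1,3-oxazol-5-ylmethyl)-1,3-oxazole-4-carbaldehyde; 6 hydroxyacetone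
Product: 7 (4R)-1,4-dihydroxy-4-[2-(1,3-oxazol-5-ylmethyl)-1,3-oxazol-4-yl]butan-2-one
Conditions: diethyl threo-2-hydroxy-3-(pyrrolidine-2-carboxamido)butanedioate (20 mol%, all three stereocentres of like configuration, as the single enantiomer that gives 7), 6 (excess), THF/H2O, −15 °C
Reagents that add atoms: none
Why: This is a direct enamine-catalysed asymmetric aldol reaction in which this class of prolinamide in aqueous THF is known to steer hydroxyacetone through its methyl-side enamine, and the amide and hydroxyl hydrogen bonds from the chosen catalyst enantiomer to the electron-poor heteroaryl aldehyde expose its Re face, which should set C6 as R.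

Step 4
Reactants: 7 (4R)-1,4-dihydroxy-4-[2-(1,3-oxazol-5-ylmethyl)-1,3-oxazol-4-yl]butan-2-one
Product: 8 (4R)-1,4-bis(tert-butyldimethylsilyloxy)-4-[2-(1,3-oxazol-5-ylmethyl)-1,3-oxazol-4-yl]butan-2-one
Conditions: TBSCl (2.5 equiv), imidazole, DMF, 0 °C to rt
Reagents that add atoms: tert-butyldimethylsilyl chloride, CC(C)(C)[Si](C)(C)Cl
Why: Standard silyl ether formation caps O3 and O6 in one operation under conditions too mild for retro-aldol cleavage or elimination, so that later only O2–H can direct the reduction of C4 and both groups can leave together at the end.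

Step 5
Reactants: 8 (4R)-1,4-bis(tert-butyldimethylsilyloxy)-4-[2-(1,3-oxazol-5-ylmethyl)-1,3-oxazol-4-yl]butan-2-one; 9 acetaldehyde
Product: 12 (1R,4R,5S)-1,4-bis(tert-butyldimethylsilyloxy)-5-hydroxy-1-[2-(1,3-oxazol-5-ylmethyl)-1,3-oxazol-4-yl]hexan-3-one, via Z-enol borinate 10 (not isolated), via boron aldolate 11 (not isolated)
Conditions: (+)-Ipc2BCl (2 equiv), Et3N, Et2O, 0 °C; 9 (5 equiv), −78 to −20 °C; then H2O2, MeOH, pH 7 buffer, 0 °C
Reagents that add atoms: none
Why: Ipc2BCl binds the C4 carbonyl oxygen and Et3N removes one C3 proton to give Z-enol borinate 10, whose boron then binds acetaldehyde and passes C3 to its carbonyl carbon through a closed six-membered chair (Zimmerman–Traxler) transition state to aldolate 11, which oxidative work-up releases as 12. The closest known reaction type is the dialkylchloroborane-mediated syn-aldol reaction of alpha-silyloxy ketones (protected dihydroxyacetone and erythrulose), including its diisopinocampheyl version with simple aldehydes. No ring is closed, the only cycle being the transient chair. C2 and C3 are created together: their syn relation follows from the Z geometry of 10 (OTBS cis to O–B and trans to the C5 chain) with the acetaldehyde methyl equatorial, and their absolute sense (Re face of acetaldehyde, hence 2S and the matching C3) comes from the isopinocampheyl ligands, the remote C6 silyl ether being expected to add little bias of its own. The step needs site selectivity between the two alpha-methylene groups, secured because C3–H is acidified by O3 and unhindered while C5–H lies next to the branched C6 bearing OTBS and ring A, and it needs chemoselectivity, secured because the amine/chloroborane pair leaves alone the CH2 between rings A and B and C2–H of ring B, which a lithium amide would attack. In one operation the chain is completed, two of the four stereocentres are set, and the O2–H/C4=O pair that steers step 6 is laid down.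

Step 6
Reactants: 12 (1R,4R,5S)-1,4-bis(tert-butyldimethylsilyloxy)-5-hydroxy-1-[2-(1,3-oxazol-5-ylmethyl)-1,3-oxazol-4-yl]hexan-3-one; 13 hexadecanal
Product: 15 (2S,3S,4S,6R)-3,6-bis(tert-butyldimethylsilyloxy)-4-hydroxy-6-[2-(1,3-oxazol-5-ylmethyl)-1,3-oxazol-4-yl]hexan-2-yl hexadecanoate, via O2-hemiacetal 14 (not isolated)
Conditions: SmI2 (30 mol%, premixed with 13 so that only trivalent samarium remains), 13 (5 equiv), THF, −10 °C
Reagents that add atoms: none
Why: In the Evans–Tishchenko reduction O2–H adds to hexadecanal, and the samarium-chelated hemiacetal 14 hands its hydride to C4 through a chair-like bicyclic transition state, which should place O4 anti to O2 (C4 = S, hence syn to O6) and leave the palmitate on O2 alone.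

Step 7
Reactants: 15 (2S,3S,4S,6R)-3,6-bis(tert-butyldimethylsilyloxy)-4-hydroxy-6-[2-(1,3-oxazol-5-ylmethyl)-1,3-oxazol-4-yl]hexan-2-yl hexadecanoate
Product: 16 (2S,3S,4S,6R)-3,4,6-trihydroxy-6-[2-(1,3-oxazol-5-ylmethyl)-1,3-oxazol-4-yl]hexan-2-yl hexadecanoate (target)
Conditions: HF·pyridine, pyridine, THF, 0 °C to rt
Reagents that add atoms: none
Why: Fluoride-mediated desilylation in a pyridine-buffered, weakly acidic medium should cleave both silyl ethers without touching a stereocentre, the ester or the oxazoles, and it avoids the alkoxide conditions that drive O2 to O3 acyl migration.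

## Compound list

1 | 5-(chloromethyl)-1,3-oxazole | ClCc1cnco1 | starting material
2 | ethyl 2-chloro-1,3-oxazole-4-carboxylate | CCOC(=O)c1coc(Cl)n1 | starting material
3 | (1,3-oxazol-5-ylmethyl)zinc chloride | Cl[Zn]Cc1cnco1 | intermediate
4 | ethyl 2-(1,3-oxazol-5-ylmethyl)-1,3-oxazole-4-carboxylate | CCOC(=O)c1coc(Cc2cnco2)n1 | intermediate
5 | 2-(1,3-oxazol-5-ylmethyl)-1,3-oxazole-4-carbaldehyde | O=Cc1coc(Cc2cnco2)n1 | intermediate
6 | hydroxyacetone | CC(=O)CO | starting material
7 | (4R)-1,4-dihydroxy-4-[2-(1,3-oxazol-5-ylmethyl)-1,3-oxazol-4-yl]butan-2-one | OCC(=O)C[C@@H](O)c1coc(Cc2cnco2)n1 | intermediate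
8 | (4R)-1,4-bis(tert-butyldimethylsilyloxy)-4-[2-(1,3-oxazol-5-ylmethyl)-1,3-oxazol-4-yl]butan-2-one | CC(C)(C)[Si](C)(C)OCC(=O)C[C@@H](O[Si](C)(C)C(C)(C)C)c1coc(Cc2cnco2)n1 | intermediate
9 | acetaldehyde | CC=O | starting material
10 | Z-enol diisopinocampheylborinate of 8 (C3=C4, ligands from (−)-α-pinene) | CC(C)(C)[Si](C)(C)O/C=C(\OB([C@H]1C[C@H]2C[C@@H]([C@@H]1C)C2(C)C)[C@H]1C[C@H]2C[C@@H]([C@@H]1C)C2(C)C)C[C@@H](O[Si](C)(C)C(C)(C)C)c1coc(Cc2cnco2)n1 | intermediate
11 | O2-diisopinocampheylboron aldolate | C[C@H](OB([C@H]1C[C@H]2C[C@@H]([C@@H]1C)C2(C)C)[C@H]1C[C@H]2C[C@@H]([C@@H]1C)C2(C)C)[C@@H](O[Si](C)(C)C(C)(C)C)C(=O)C[C@@H](O[Si](C)(C)C(C)(C)C)c1coc(Cc2cnco2)n1 | intermediate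
12 | (1R,4R,5S)-1,4-bis(tert-butyldimethylsilyloxy)-5-hydroxy-1-[2-(1,3-oxazol-5-ylmethyl)-1,3-oxazol-4-yl]hexan-3-one | C[C@H](O)[C@@H](O[Si](C)(C)C(C)(C)C)C(=O)C[C@@H](O[Si](C)(C)C(C)(C)C)c1coc(Cc2cnco2)n1 | intermediate
13 | hexadecanal | CCCCCCCCCCCCCCCC=O | starting material
14 | hemiacetal of 12 with 13 at O2 (drawn metal-free, samarium-bound in the flask, hemiacetal carbon undefined) | CCCCCCCCCCCCCCCC(O)O[C@@H](C)[C@@H](O[Si](C)(C)C(C)(C)C)C(=O)C[C@@H](O[Si](C)(C)C(C)(C)C)c1coc(Cc2cnco2)n1 | intermediate
15 | (2S,3S,4S,6R)-3,6-bis(tert-butyldimethylsilyloxy)-4-hydroxy-6-[2-(1,3-oxazol-5-ylmethyl)-1,3-oxazol-4-yl]hexan-2-yl hexadecanoate | CCCCCCCCCCCCCCCC(=O)O[C@@H](C)[C@@H](O[Si](C)(C)C(C)(C)C)[C@@H](O)C[C@@H](O[Si](C)(C)C(C)(C)C)c1coc(Cc2cnco2)n1 | intermediate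
16 | (2S,3S,4S,6R)-3,4,6-trihydroxy-6-[2-(1,3-oxazol-5-ylmethyl)-1,3-oxazol-4-yl]hexan-2-yl hexadecanoate | CCCCCCCCCCCCCCCC(=O)O[C@@H](C)[C@@H](O)[C@@H](O)C[C@@H](O)c1coc(Cc2cnco2)n1 | target

## Step count and risks

Total step count: 7. Longest linear sequence: 7 steps (from 1 or 2 to 16).

Steps most likely to fail:

1. Step 5.
   - Enolisation may run towards C5 instead of C3, with later loss of the C6 silyloxy group. The isopinocampheyl ligands may also discriminate the acetaldehyde faces poorly.
   - The fallback sets out from 8. Short exposure to HF·pyridine in pyridine/THF at 0 °C cleaves only the primary silyl ether and gives the alpha-hydroxy ketone F1.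
   - A dinuclear zinc catalyst is made from Et2Zn and the ProPhenol ligand enantiomer chosen for Re-face attack. It holds O3 and O4 as a chelated zinc enediolate, so only C3 can react, and adds it to slowly dosed acetaldehyde 9 (direct catalytic syn-aldol of alpha-hydroxy ketones) to give the syn-2,3-diol ketone F2.
   - Evans–Tishchenko reduction with 13 follows. Only the O2 hemiacetal reaches C4 through a six-membered array, which gives the mono-silylated palmitate F3.
   - HF·pyridine then gives 16, where the fallback comes back to the route.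

2. Step 3.
   - Reaction through the more substituted hydroxy-enamine would lead to the branched 1,2-diol series. Retro-aldol equilibration would erode the enantioselectivity at C6.
   - The fallback sets out from 5. Brown allylation with (+)-Ipc2B(allyl) (Re-face attack) gives the homoallylic alcohol F4.
   - TBSCl/imidazole gives the silyl ether F5. OsO4 (cat.)/NMO gives the terminal diol F6 as an inconsequential mixture at the new carbinol.
   - One equivalent of TBSCl caps the primary hydroxyl to give the secondary alcohol F7. Dess–Martin oxidation returns to the route at 8.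

3. Step 6.
   - Residual divalent samarium may cleave the alpha-silyloxy group reductively. The aldol may fragment by retro-aldol. The acyl group may migrate from O2 to O4 on long exposure.
   - The fallback sets out from 12. Evans–Saksena reduction (Me4NBH(OAc)3, MeCN/AcOH, −30 °C) delivers hydride from O2-bound boron and gives the 2,4-anti diol F8.
   - Sterically controlled mono-acylation of the less hindered methyl carbinol O2 follows, with palmitoyl chloride and 2,4,6-collidine at low temperature. The O4 isomer is recycled by methanolysis. This returns to the route at 15.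

## Further compounds

F1 | step 5 | (4R)-4-(tert-butyldimethylsilyloxy)-1-hydroxy-4-[2-(1,3-oxazol-5-ylmethyl)-1,3-oxazol-4-yl]butan-2-one | OCC(=O)C[C@@H](O[Si](C)(C)C(C)(C)C)c1coc(Cc2cnco2)n1
F2 | step 5 | (1R,4R,5S)-1-(tert-butyldimethylsilyloxy)-4,5-dihydroxy-1-[2-(1,3-oxazol-5-ylmethyl)-1,3-oxazol-4-yl]hexan-3-one | C[C@H](O)[C@@H](O)C(=O)C[C@@H](O[Si](C)(C)C(C)(C)C)c1coc(Cc2cnco2)n1
F3 | step 5 | (2S,3S,4S,6R)-6-(tert-butyldimethylsilyloxy)-3,4-dihydroxy-6-[2-(1,3-oxazol-5-ylmethyl)-1,3-oxazol-4-yl]hexan-2-yl hexadecanoate | CCCCCCCCCCCCCCCC(=O)O[C@@H](C)[C@@H](O)[C@@H](O)C[C@@H](O[Si](C)(C)C(C)(C)C)c1coc(Cc2cnco2)n1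
F4 | step 3 | (1R)-1-[2-(1,3-oxazol-5-ylmethyl)-1,3-oxazol-4-yl]but-3-en-1-ol | C=CC[C@@H](O)c1coc(Cc2cnco2)n1
F5 | step 3 | (1R)-1-(tert-butyldimethylsilyloxy)-1-[2-(1,3-oxazol-5-ylmethyl)-1,3-oxazol-4-yl]but-3-ene | C=CC[C@@H](O[Si](C)(C)C(C)(C)C)c1coc(Cc2cnco2)n1
F6 | step 3 | (4R)-4-(tert-butyldimethylsilyloxy)-4-[2-(1,3-oxazol-5-ylmethyl)-1,3-oxazol-4-yl]butane-1,2-diol (both C2 epimers) | OCC(O)C[C@@H](O[Si](C)(C)C(C)(C)C)c1coc(Cc2cnco2)n1
F7 | step 3 | (4R)-1,4-bis(tert-butyldimethylsilyloxy)-4-[2-(1,3-oxazol-5-ylmethyl)-1,3-oxazol-4-yl]butan-2-ol (both C2 epimers) | CC(C)(C)[Si](C)(C)OCC(O)C[C@@H](O[Si](C)(C)C(C)(C)C)c1coc(Cc2cnco2)n1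
F8 | step 6 | 2,4-anti diol, C2/C3/C4/C6 configured as in 15: 3,6-bis(tert-butyldimethylsilyloxy)-6-[2-(1,3-oxazol-5-ylmethyl)-1,3-oxazol-4-yl]hexane-2,4-diol | C[C@H](O)[C@@H](O[Si](C)(C)C(C)(C)C)[C@@H](O)C[C@@H](O[Si](C)(C)C(C)(C)C)c1coc(Cc2cnco2)n1
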